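| setting | elm | oak | flask |
|---|---|---|---|
| left-handed substrate | 0.10 M | 0.10 M | 0.10 M |
| right-handed substrate | 0.10 M | 0.10 M | 0.10 M |
| partner | 0.40 M | 0.40 M | 0.400 M |
| free catalyst | 0.85 mM | 3.4 mM | 1.7 mM |
| remark | run made earlier | run made earlier |  |
| time |  |  | 3.0 min |

| run | time / min | left-handed substrate / % | right-handed substrate / % |
|---|---|---|---|
| elm | 0.417 | 23.5 | 28.9 |
| elm | 1.33 | 12.6 | 15.1 |
| elm | 2.50 | 8.7 | 9.7 |
| elm | 4.00 | 6.8 | 7.1 |
| oak | 0.250 | 15.1 | 24.5 |
| oak | 0.667 | 6.2 | 11.0 |
| oak | 1.50 | 2.9 | 4.0 |
| oak | 4.00 | 0.2 | 0.1 |

(scatter of a reading: 0.5 percentage points)

- free catalyst is single-handed; left-handed substrate and right-handed substrate are mirror images of each other, charged as a racemate, each of them at the stated concentration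
- on the list of suspects stand: partner + free catalyst + left-handed substrate -> free catalyst + left-handed product; partner + free catalyst + right-handed substrate -> free catalyst + right-handed product; left-handed substrate <-> right-handed substrate; 2 partner -> self-condensation product; 2 free catalyst <-> resting dimer; free catalyst -> spent catalyst
- an excess is the difference of the two amounts in percent of their sum
- an excess is below zero if the other one leads

1. part of the left-handed substrate and right-handed substrate charged together that has reacted at 3.0 min
2. excess of left-handed product over right-handed product in the product at 3.0 min
3. excess of right-handed substrate over left-handed substrate among what is left of the two at 3.0 min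

1. A single pseudo-first-order constant cannot describe the elm run: the exposure, ln of charged over remaining for the two substrates together, divided by time, reads 1.55 min⁻¹ at 0.417 min but 0.493 min⁻¹ at 4.00 min, a fall, so the exposure itself, the mean constant times the time, is what gets carried from run to run.

2. The decision is whether the flask keeps 1.7 mM of free catalyst or goes up to the 3.4 mM of oak, and that hangs on how exposure follows the charge at equal time: at 1.50 min the oak run reads 2.67 and the elm run, interpolated, 1.34, which gives as a reading the catalyst exponent, the power of the catalyst charge that exposure follows at fixed time, 0.497.

3. The elm run, interpolated to 3.0 min, stands at exposure 1.79, and the exponent raises this to 2.52 for the flask, so my own reckoning has 92.0% reacted; twice the catalyst multiplies exposure by 1.41 to 3.56, which by the same reckoning leaves 2.86% of the two substrates instead of 8.04%. The flask is run as charged, at 1.7 mM, and that difference is what the extra catalyst buys by this reckoning.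

4. The forecast says 92.5% reacted, a product excess of 19% and a substrate excess of 5.5%, reading the weak response to the catalyst charge as “a resting dimer in equilibrium with active monomer”; its conversion lies 0.50 percentage points above my reckoning, its exposure being about 2.6.

5. The flask gives 93.3% reacted, a product excess of 14.5% and a substrate excess of 8.82%.

    partner + free catalyst + left-handed substrate → free catalyst + left-handed product (k = 290 L² mol⁻² s⁻¹)
    partner + free catalyst + right-handed substrate → free catalyst + right-handed product (k = 170 L² mol⁻² s⁻¹)
    left-handed substrate ⇌ right-handed substrate (k = 0.0120 s⁻¹)
    2 partner → self-condensation product (k = 0.0230 L mol⁻¹ s⁻¹)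
    2 free catalyst ⇌ resting dimer, settled at all times (K = 1300 L mol⁻¹)
    free catalyst → spent catalyst (k = 0.00700 s⁻¹)

At 3.00 min the flask holds its catalyst as 27.0% free catalyst, 32.3% resting dimer and 40.6% spent catalyst. Its exposure of 2.70 against the elm value corresponds to a catalyst exponent of 0.598 between these two charges, where the readings gave 0.497.

6. For a neighbour flask charged with 0.0029 M of free catalyst, the exponent 0.497 gives exposure 3.29, hence 96.3% reacted at 3.0 min. The computed neighbour flask stands at 97.5%.

The runs were computed with constants of no real substance; the scatter is artificial.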